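**Strategy.** Everything rests on reading the 3(2H)-furanone (ring O–C10–C1–C2–C3, germacrane numbering) as the cyclodehydrated form of an open-chain α'-hydroxy-1,3-diketone whose tertiary carbinol C10, with its methyl group and ring oxygen, is (S)-lactic acid. In one flask the methyl-ketone enolate (C2) of a stereodefined C2–C7 chain is acylated at C1 by an allylated lactic acid dioxolanone (C1, C10, C14, C9, C8), and acid then joins the C10 oxygen to C3. The key step thus unites both halves and closes the furanone. A chromium-mediated intramolecular allylation (C7–C8) later closes the ten-membered carbocycle and the trans-fused α-methylene lactone.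

Key step: step 7

Remark: atom labels follow germacrane numbering (C1 furanone C=O, C2 =CH, C3 O–C=, C4 CH with methyl C15, C5 CHOH, C6 CH–O-isobutyryl, C7, C8 CH–O of the lactone, C9 CH2, C10 quaternary with methyl C14, C11–C13 methylene lactone). The C7 carbinol epimers formed in step 11 are carried together because C7 becomes sp2 in step 13.

Step 1
Reactants: 1 (S)-lactic acid; 2 pivaldehyde
Product: 3 (2S,5S)-2-tert-butyl-5-methyl-1,3-dioxolan-4-one
Conditions: TsOH·H2O (cat.), H2SO4 (cat.), pentane, reflux, Dean–Stark; crystallisation from pentane/Et2O at −78 °C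
Reagents that add atoms: none
Why: Acid-catalysed acetalisation with removal of water; the new acetal centre should form mainly cis to the methyl group, and the cis isomer is purified by low-temperature crystallisation.

Step 2
Reactants: 3 (2S,5S)-2-tert-butyl-5-methyl-1,3-dioxolan-4-one; 4 allyl bromide
Product: 6 (2S,5R)-2-tert-butyl-5-methyl-5-(prop-2-en-1-yl)-1,3-dioxolan-4-one, via lithium dioxolanone enolate 5 (not isolated)
Conditions: LiN(i-Pr)2, THF, −78 °C; then 4, −78 to −30 °C
Reagents that add atoms: none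
Why: Enolate alkylation with self-regeneration of the stereocentre: the planar enolate is allylated on the face anti to the tert-butyl group, which sets the quaternary centre (future C10) as R.

Step 3
Reactants: 7 (R)-solketal [(R)-(2,2-dimethyl-1,3-dioxolan-4-yl)methanol]
Product: 8 (S)-2,2-dimethyl-1,3-dioxolane-4-carbaldehyde
Conditions: (COCl)2, DMSO, CH2Cl2, −78 °C; Et3N, −78 to 0 °C; used at once
Reagents that add atoms: none
Why: Swern oxidation of the primary alcohol, which should not epimerise the α-alkoxy centre (future C6) at low temperature.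

Step 4
Reactants: 8 (S)-2,2-dimethyl-1,3-dioxolane-4-carbaldehyde; 9 cis-2-butene
Product: 12 (1S,2R)-1-[(4S)-2,2-dimethyl-1,3-dioxolan-4-yl]-2-methylbut-3-en-1-ol, via (Z)-crotyldiisopinocampheylborane 10 (not isolated), via borinate adduct 11 (not isolated)
Conditions: 9, n-BuLi, KOt-Bu, THF, −45 °C; (−)-B-methoxydiisopinocampheylborane [from (+)-α-pinene], −78 °C; BF3·OEt2; 8, −78 °C; then NaOH, H2O2, 0 °C to rt
Reagents that add atoms: none
Why: Brown (Z)-crotylboration through a chair Zimmerman–Traxler transition state: the Z geometry gives the 4,5-syn relationship, and the isopinocampheyl ligands from (+)-α-pinene direct the crotyl group to the Si face of the aldehyde (5S), so that reagent control should override the Felkin preference and set C4 and C5 syn to the C6 oxygen.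

Step 5
Reactants: 12 (1S,2R)-1-[(4S)-2,2-dimethyl-1,3-dioxolan-4-yl]-2-methylbut-3-en-1-ol
Product: 13 (4S)-4-[(1S,2R)-1-[(4-methoxybenzyl)oxy]-2-methylbut-3-en-1-yl]-2,2-dimethyl-1,3-dioxolane
Conditions: NaH, 4-methoxybenzyl chloride, Bu4NI (cat.), THF/DMF, 0 °C to rt
Reagents that add atoms: 4-methoxybenzyl chloride, COc1ccc(CCl)cc1
Why: Williamson etherification; the PMB ether blocks the C5 oxygen so that only the C10 hydroxyl can cyclise in step 7, and it should survive every acid stage until its oxidative removal.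

Step 6
Reactants: 13 (4S)-4-[(1S,2R)-1-[(4-methoxybenzyl)oxy]-2-methylbut-3-en-1-yl]-2,2-dimethyl-1,3-dioxolane
Product: 14 (3S,4S)-4-[(4S)-2,2-dimethyl-1,3-dioxolan-4-yl]-4-[(4-methoxybenzyl)oxy]-3-methylbutan-2-one
Conditions: PdCl2 (10 mol %), CuCl, O2 (1 atm), DMF/H2O (7:1), rt
Reagents that add atoms: water, O
Why: Tsuji–Wacker oxidation: Markovnikov hydroxypalladation of the terminal alkene and β-hydride elimination give the methyl ketone C3(=O)–C2H3 without touching the adjacent C4 stereocentre.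

Step 7
Reactants: 14 (3S,4S)-4-[(4S)-2,2-dimethyl-1,3-dioxolan-4-yl]-4-[(4-methoxybenzyl)oxy]-3-methylbutan-2-one; 6 (2S,5R)-2-tert-butyl-5-methyl-5-(prop-2-en-1-yl)-1,3-dioxolan-4-one
Product: 17 (2R)-5-{(1S,2S)-1-[(4S)-2,2-dimethyl-1,3-dioxolan-4-yl]-1-[(4-methoxybenzyl)oxy]propan-2-yl}-2-methyl-2-(prop-2-en-1-yl)furan-3(2H)-one, via lithium ketone enolate 15 (not isolated), via hydroxy diketone 16 (not isolated)
Conditions: LiN(SiMe3)2 (2.3 equiv), THF, −78 °C; 6, −78 to −20 °C; 1 M HCl quench at −20 °C; crude product, CSA (5 mol %), 4 Å MS, CH2Cl2, rt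
Reagents that add atoms: none
Why: The kinetic lithium enolate of 14 (deprotonated at the C2 methyl, not at the branched C4) attacks the activated lactone carbonyl of 6 in a crossed Claisen acylation; the tetrahedral adduct collapses, the hemiacetal alkoxide loses pivaldehyde, and the excess base stores the product as its diketonate, which the acid quench releases as α'-hydroxy-1,3-diketone 16. Under acid the tertiary C10 hydroxyl then adds to the C3 carbonyl (5-exo-trig hemiketalisation) and loss of water gives the endocyclic C2=C3 bond, which is the classical cyclodehydration of α'-hydroxy-β-diketones to 3(2H)-furanones. The closest precedent for the first stage is the known self-acylation of dioxolanone enolates at the same carbonyl. No stereocentre is created: C10 is carried unchanged from lactic acid through 6, and C4, C5 and C6 are spectators. The step needs regioselective enolisation (secured by the hindered amide base at −78 °C and the unbranched methyl group), O–C3 closure by the C10 hydroxyl only (the C5 and C6/C7 oxygens are masked as PMB ether and acetonide, which anhydrous CSA should leave intact), and retention at C4 (the diketone enolises between C1 and C3, away from C4).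

Step 8
Reactants: 17 (2R)-5-{(1S,2S)-1-[(4S)-2,2-dimethyl-1,3-dioxolan-4-yl]-1-[(4-methoxybenzyl)oxy]propan-2-yl}-2-methyl-2-(prop-2-en-1-yl)furan-3(2H)-one
Product: 18 (2R)-5-{(2S,3S,4S)-4,5-dihydroxy-3-[(4-methoxybenzyl)oxy]pentan-2-yl}-2-methyl-2-(prop-2-en-1-yl)furan-3(2H)-one
Conditions: AcOH/H2O (4:1), 40 °C
Reagents that add atoms: none
Why: Acid-catalysed hydrolysis of the terminal isopropylidene acetal, which should leave the PMB ether, the vinylogous ester and the allyl group untouched.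

Step 9
Reactants: 18 (2R)-5-{(2S,3S,4S)-4,5-dihydroxy-3-[(4-methoxybenzyl)oxy]pentan-2-yl}-2-methyl-2-(prop-2-en-1-yl)furan-3(2H)-one
Product: 19 (2R)-5-{(2S,3S,4S)-3-[(4-methoxybenzyl)oxy]-4,5-bis[(triethylsilyl)oxy]pentan-2-yl}-2-methyl-2-(prop-2-en-1-yl)furan-3(2H)-one
Conditions: triethylsilyl triflate (2.5 equiv), 2,6-lutidine, CH2Cl2, −78 °C
Reagents that add atoms: triethylsilyl trifluoromethanesulfonate, CC[Si](CC)(CC)OS(=O)(=O)C(F)(F)F
Why: Silylation of both hydroxyls with the reactive silyl triflate; the primary TES ether can be oxidised off directly in step 10, and a silyl ether at C6 (not the final ester) is used because an acyl group would migrate to the C7 alkoxide in step 11.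

Step 10
Reactants: 19 (2R)-5-{(2S,3S,4S)-3-[(4-methoxybenzyl)oxy]-4,5-bis[(triethylsilyl)oxy]pentan-2-yl}-2-methyl-2-(prop-2-en-1-yl)furan-3(2H)-one
Product: 20 (2R,3S,4S)-3-[(4-methoxybenzyl)oxy]-4-[(5R)-5-methyl-4-oxo-5-(prop-2-en-1-yl)-4,5-dihydrofuran-2-yl]-2-[(triethylsilyl)oxy]pentanal
Conditions: (COCl)2, DMSO, CH2Cl2, −78 to −40 °C; Et3N, −78 to 0 °C
Reagents that add atoms: none
Why: Swern oxidation: activated DMSO cleaves and oxidises primary TES ethers directly to aldehydes while secondary TES ethers and the PMB ether are left, so no separate deprotection is needed.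

Step 11
Reactants: 20 (2R,3S,4S)-3-[(4-methoxybenzyl)oxy]-4-[(5R)-5-methyl-4-oxo-5-(prop-2-en-1-yl)-4,5-dihydrofuran-2-yl]-2-[(triethylsilyl)oxy]pentanal; 21 methyl acrylate
Product: 22 methyl (4S,5S,6S)-3-hydroxy-5-[(4-methoxybenzyl)oxy]-2-methylidene-6-[(5R)-5-methyl-4-oxo-5-(prop-2-en-1-yl)-4,5-dihydrofuran-2-yl]-4-[(triethylsilyl)oxy]heptanoate (both C3 carbinol epimers)
Conditions: DABCO (1 equiv), MeOH (cat.), neat 21, rt
Reagents that add atoms: none
Why: Morita–Baylis–Hillman reaction of the activated α-silyloxy aldehyde; the new carbinol centre (C7) is not controlled and need not be, because C7 becomes sp2 in step 13.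

Step 12
Reactants: 22 methyl (4S,5S,6S)-3-hydroxy-5-[(4-methoxybenzyl)oxy]-2-methylidene-6-[(5R)-5-methyl-4-oxo-5-(prop-2-en-1-yl)-4,5-dihydrofuran-2-yl]-4-[(triethylsilyl)oxy]heptanoate
Product: 24 methyl (4S,5S,6S)-3-hydroxy-5-[(4-methoxybenzyl)oxy]-2-methylidene-6-[(5R)-5-methyl-4-oxo-5-(2-oxoethyl)-4,5-dihydrofuran-2-yl]-4-[(triethylsilyl)oxy]heptanoate, via triol 23 (not isolated)
Conditions: OsO4 (2 mol %), NaIO4 (4 equiv), 2,6-lutidine, dioxane/H2O (3:1), rt
Reagents that add atoms: osmium tetroxide, O=[Os](=O)(=O)=O; sodium periodate, [Na+].[O-]I(=O)(=O)=O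
Why: Lemieux–Johnson oxidation (catalytic dihydroxylation, then periodate cleavage): the electrophilic OsO4 should attack the unhindered monosubstituted allyl alkene in preference to the electron-poor acrylate and the hindered push–pull C2=C3 bond of the furanone, unmasking the C8 aldehyde.

Step 13
Reactants: 24 methyl (4S,5S,6S)-3-hydroxy-5-[(4-methoxybenzyl)oxy]-2-methylidene-6-[(5R)-5-methyl-4-oxo-5-(2-oxoethyl)-4,5-dihydrofuran-2-yl]-4-[(triethylsilyl)oxy]heptanoate
Product: 25 methyl (2Z,4S,5S,6S)-2-(bromomethyl)-5-[(4-methoxybenzyl)oxy]-6-[(5R)-5-methyl-4-oxo-5-(2-oxoethyl)-4,5-dihydrofuran-2-yl]-4-[(triethylsilyl)oxy]hept-2-enoate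
Conditions: NBS, Me2S, CH2Cl2, 0 °C; then 24, 0 °C to rt
Reagents that add atoms: N-bromosuccinimide, O=C1CCC(=O)N1Br
Why: Corey–Kim-type activation of the allylic alcohol as an alkoxysulfonium salt and SN2′ attack of bromide (allylic transposition), which should give the thermodynamically preferred Z-2-(bromomethyl)enoate from both carbinol epimers and leave the aldehyde alone.

Step 14
Reactants: 25 methyl (2Z,4S,5S,6S)-2-(bromomethyl)-5-[(4-methoxybenzyl)oxy]-6-[(5R)-5-methyl-4-oxo-5-(2-oxoethyl)-4,5-dihydrofuran-2-yl]-4-[(triethylsilyl)oxy]hept-2-enoate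
Product: 27 the 5-O-PMB, 6-hydroxy macrolactone (the target lacking the isobutyryl group and carrying PMB on O5; spatial arrangement at C4, C5, C6, C7, C8, C10 as in 29), via TES lactone 26 (not isolated)
Conditions: CrCl2 (8 equiv), THF (2 mM, slow addition of 25), rt; then 1 M HCl, THF, rt
Reagents that add atoms: none
Why: Intramolecular Nozaki–Hiyama (Barbier-type) allylation: the allylchromium formed from the bromide adds through its γ-carbon C7 to the C8 aldehyde in a chair six-membered transition state with the C9 and C6 chains equatorial (anti adduct, 7,8-trans) and the aldehyde anti to the C6 silyloxy branch, so that C7 (R) and C8 (S) should form with all ring substituents on alternating faces of the furanone-preorganised ten-membered ring; the C8 chromium alkoxide lactonises onto the methyl ester, and the acid stage completes lactonisation and removes the TES group.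

Step 15
Reactants: 27 the 5-O-PMB, 6-hydroxy macrolactone
Product: 28 the 5-O-PMB ether of the target (6-O-isobutyrate)
Conditions: isobutyric anhydride, DMAP (cat.), pyridine, CH2Cl2, rt
Reagents that add atoms: isobutyric anhydride, CC(C)C(=O)OC(=O)C(C)C
Why: DMAP-catalysed acylation of the only free hydroxyl (C6), which should be faster than any translactonisation.

Step 16
Reactants: 28 the 5-O-PMB ether of the target
Product: 29 CNP0141385.1 (target)
Conditions: DDQ, CH2Cl2/pH 7 buffer (10:1), 0 °C to rt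
Reagents that add atoms: none
Why: Oxidative PMB ether cleavage by DDQ (benzylic hydride abstraction, then hydrolysis of the oxocarbenium ion) under neutral buffered conditions that should not cause acyl migration, elimination of the C5 hydroxyl or attack on the methylene lactone.

**Compound list**

1 | (S)-lactic acid | C[C@H](O)C(=O)O | starting material
2 | pivaldehyde | CC(C)(C)C=O | starting material
3 | (2S,5S)-2-tert-butyl-5-methyl-1,3-dioxolan-4-one | C[C@@H]1O[C@H](C(C)(C)C)OC1=O | intermediate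
4 | allyl bromide | C=CCBr | starting material
5 | lithium (2S)-2-tert-butyl-5-methyl-1,3-dioxol-4-olate (enolate of 3) | [Li+].CC1=C([O-])O[C@@H](C(C)(C)C)O1 | intermediate (not isolated)
6 | (2S,5R)-2-tert-butyl-5-methyl-5-(prop-2-en-1-yl)-1,3-dioxolan-4-one | C[C@]1(CC=C)O[C@H](C(C)(C)C)OC1=O | intermediate
7 | (R)-solketal | OC[C@@H]1COC(C)(C)O1 | starting material
8 | (S)-2,2-dimethyl-1,3-dioxolane-4-carbaldehyde | O=C[C@@H]1COC(C)(C)O1 | intermediate
9 | cis-2-butene | C/C=C\C | starting material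
10 | (Z)-crotyldiisopinocampheylborane (isopinocampheyl groups from (+)-α-pinene) | C/C=C\CB([C@@H]1C[C@@H]2C[C@H]([C@H]1C)C2(C)C)[C@@H]3C[C@@H]4C[C@H]([C@H]3C)C4(C)C | intermediate (not isolated)
11 | diisopinocampheylborinate ester of 12 | C=C[C@@H](C)[C@H](OB([C@@H]2C[C@@H]3C[C@H]([C@H]2C)C3(C)C)[C@@H]4C[C@@H]5C[C@H]([C@H]4C)C5(C)C)[C@@H]1COC(C)(C)O1 | intermediate (not isolated)
12 | (1S,2R)-1-[(4S)-2,2-dimethyl-1,3-dioxolan-4-yl]-2-methylbut-3-en-1-ol | C=C[C@@H](C)[C@H](O)[C@@H]1COC(C)(C)O1 | intermediate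
13 | (4S)-4-[(1S,2R)-1-[(4-methoxybenzyl)oxy]-2-methylbut-3-en-1-yl]-2,2-dimethyl-1,3-dioxolane | C=C[C@@H](C)[C@H](OCc2ccc(OC)cc2)[C@@H]1COC(C)(C)O1 | intermediate
14 | (3S,4S)-4-[(4S)-2,2-dimethyl-1,3-dioxolan-4-yl]-4-[(4-methoxybenzyl)oxy]-3-methylbutan-2-one | CC(=O)[C@@H](C)[C@H](OCc2ccc(OC)cc2)[C@@H]1COC(C)(C)O1 | intermediate
15 | lithium enolate of 14 (C2 methylene enolate) | [Li+].C=C([O-])[C@@H](C)[C@H](OCc2ccc(OC)cc2)[C@@H]1COC(C)(C)O1 | intermediate (not isolated)
16 | (1S,2S,6R)-1-[(4S)-2,2-dimethyl-1,3-dioxolan-4-yl]-6-hydroxy-1-[(4-methoxybenzyl)oxy]-2,6-dimethylnon-8-ene-3,5-dione | C=CC[C@@](C)(O)C(=O)CC(=O)[C@@H](C)[C@H](OCc2ccc(OC)cc2)[C@@H]1COC(C)(C)O1 | intermediate (not isolated)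
17 | (2R)-5-{(1S,2S)-1-[(4S)-2,2-dimethyl-1,3-dioxolan-4-yl]-1-[(4-methoxybenzyl)oxy]propan-2-yl}-2-methyl-2-(prop-2-en-1-yl)furan-3(2H)-one | C=CC[C@@]1(C)OC(=CC1=O)[C@@H](C)[C@H](OCc3ccc(OC)cc3)[C@@H]2COC(C)(C)O2 | intermediate
18 | (2R)-5-{(2S,3S,4S)-4,5-dihydroxy-3-[(4-methoxybenzyl)oxy]pentan-2-yl}-2-methyl-2-(prop-2-en-1-yl)furan-3(2H)-one | C=CC[C@@]1(C)OC(=CC1=O)[C@@H](C)[C@H](OCc2ccc(OC)cc2)[C@@H](O)CO | intermediate
19 | (2R)-5-{(2S,3S,4S)-3-[(4-methoxybenzyl)oxy]-4,5-bis[(triethylsilyl)oxy]pentan-2-yl}-2-methyl-2-(prop-2-en-1-yl)furan-3(2H)-one | C=CC[C@@]1(C)OC(=CC1=O)[C@@H](C)[C@H](OCc2ccc(OC)cc2)[C@@H](O[Si](CC)(CC)CC)CO[Si](CC)(CC)CC | intermediate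
20 | (2R,3S,4S)-3-[(4-methoxybenzyl)oxy]-4-[(5R)-5-methyl-4-oxo-5-(prop-2-en-1-yl)-4,5-dihydrofuran-2-yl]-2-[(triethylsilyl)oxy]pentanal | C=CC[C@@]1(C)OC(=CC1=O)[C@@H](C)[C@H](OCc2ccc(OC)cc2)[C@@H](O[Si](CC)(CC)CC)C=O | intermediate
21 | methyl acrylate | C=CC(=O)OC | starting material
22 | methyl (4S,5S,6S)-3-hydroxy-5-[(4-methoxybenzyl)oxy]-2-methylidene-6-[(5R)-5-methyl-4-oxo-5-(prop-2-en-1-yl)-4,5-dihydrofuran-2-yl]-4-[(triethylsilyl)oxy]heptanoate (C3 epimers) | C=CC[C@@]1(C)OC(=CC1=O)[C@@H](C)[C@H](OCc2ccc(OC)cc2)[C@@H](O[Si](CC)(CC)CC)C(O)C(=C)C(=O)OC | intermediate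
23 | triol from dihydroxylation of the allyl group of 22 | OCC(O)C[C@@]1(C)OC(=CC1=O)[C@@H](C)[C@H](OCc2ccc(OC)cc2)[C@@H](O[Si](CC)(CC)CC)C(O)C(=C)C(=O)OC | intermediate (not isolated)
24 | methyl (4S,5S,6S)-3-hydroxy-5-[(4-methoxybenzyl)oxy]-2-methylidene-6-[(5R)-5-methyl-4-oxo-5-(2-oxoethyl)-4,5-dihydrofuran-2-yl]-4-[(triethylsilyl)oxy]heptanoate (C3 epimers) | O=CC[C@@]1(C)OC(=CC1=O)[C@@H](C)[C@H](OCc2ccc(OC)cc2)[C@@H](O[Si](CC)(CC)CC)C(O)C(=C)C(=O)OC | intermediate
25 | methyl (2Z,4S,5S,6S)-2-(bromomethyl)-5-[(4-methoxybenzyl)oxy]-6-[(5R)-5-methyl-4-oxo-5-(2-oxoethyl)-4,5-dihydrofuran-2-yl]-4-[(triethylsilyl)oxy]hept-2-enoate | O=CC[C@@]1(C)OC(=CC1=O)[C@@H](C)[C@H](OCc2ccc(OC)cc2)[C@@H](O[Si](CC)(CC)CC)/C=C(\CBr)C(=O)OC | intermediate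
26 | 5-O-PMB, 6-O-TES macrolactone (bridged furanone and trans-fused α-methylene lactone closed; configuration as in 29) | C=C1C(=O)O[C@H]2C[C@@]3(C)OC(=CC3=O)[C@@H](C)[C@H](OCc4ccc(OC)cc4)[C@@H](O[Si](CC)(CC)CC)[C@H]12 | intermediate (not isolated)
27 | 5-O-PMB, 6-hydroxy macrolactone (configuration as in 29) | C=C1C(=O)O[C@H]2C[C@@]3(C)OC(=CC3=O)[C@@H](C)[C@H](OCc4ccc(OC)cc4)[C@@H](O)[C@H]12 | intermediate
28 | 5-O-PMB ether of the target (6-O-isobutyrate) | C=C1C(=O)O[C@H]2C[C@@]3(C)OC(=CC3=O)[C@@H](C)[C@H](OCc4ccc(OC)cc4)[C@@H](OC(=O)C(C)C)[C@H]12 | intermediate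
29 | CNP0141385.1, (4S,5S,6S,7R,8S,10R) in germacrane numbering | C=C1C(=O)O[C@H]2C[C@@]3(C)OC(=CC3=O)[C@@H](C)[C@H](O)[C@@H](OC(=O)C(C)C)[C@H]12 | target

**Step count.** 16 steps in total. The longest linear sequence is 14 steps (steps 3–16, from (R)-solketal 7); the dioxolanone branch (steps 1–2) joins at step 7.

**Steps most likely to fail**

1. Step 14 (ring closure). Intermolecular allylation may compete with closure of the ten-membered ring, and simple diastereoselection may go the wrong way (syn instead of anti addition), giving the cis-fused C8 epimer. The fallback sets out from 25 and comes back at 26; it fixes C8 by an invertive C–O bond formation and no longer by the C–C bond-forming event. The chromium step is worked up without acid so that the C8-epimeric TES lactone F1 is isolated. LiOH (THF/H2O, 0 °C) opens it to the hydroxy acid F2. An intramolecular Mitsunobu lactonisation (PPh3, DIAD, toluene) then recloses the lactone with inversion at C8 to give 26, which is taken through the acid stage to 27.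

2. Step 7 (key step). Acylation of the enolate at the hindered lactone carbonyl of 6 may be slow, so that proton transfer or decomposition of the enolate takes over before the diketone forms. The fallback sets out from 6 and 13 and comes back at 16; it builds the diketone by aldol addition and oxidation. MeLi (THF, −78 °C) opens 6 to (R)-3-hydroxy-3-methylhex-5-en-2-one F3. OsO4/NaIO4 cleaves the alkene of 13 to (2S,3S)-3-[(4S)-2,2-dimethyl-1,3-dioxolan-4-yl]-3-[(4-methoxybenzyl)oxy]-2-methylpropanal F4. The dianion of F3 (LiN(i-Pr)2, 2 equiv) adds to F4 in an aldol reaction to give the β-hydroxy ketone F5. Dess–Martin oxidation of F5 gives 16, which is cyclodehydrated with CSA as in step 7 to 17.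

3. Step 4 (crotylboration). Reagent control may erode in this mismatched double diastereodifferentiation, with Felkin-type attack giving the 4,5-syn-5,6-anti diastereomer. The fallback sets out from 8 and comes back at 14; it uses auxiliary control. The boron enolate of (S)-4-benzyl-3-propanoyloxazolidin-2-one (Bu2BOTf, i-Pr2NEt) adds to 8 in an Evans syn-aldol reaction to give the imide F6. Me3Al/MeONHMe·HCl converts F6 into the Weinreb amide F7. 4-Methoxybenzyl trichloroacetimidate with catalytic CSA gives the PMB ether F8. MeMgBr then gives methyl ketone 14.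

**Further compounds**

F1 | step 14 | C8 epimer of 26 (cis-fused lactone, 5-O-PMB, 6-O-TES) | C=C1C(=O)O[C@@H]2C[C@@]3(C)OC(=CC3=O)[C@@H](C)[C@H](OCc4ccc(OC)cc4)[C@@H](O[Si](CC)(CC)CC)[C@H]12
F2 | step 14 | seco hydroxy acid of F1 (free C8 hydroxyl and C12 acid) | OC(=O)C(=C)[C@@H]1[C@H](O)C[C@@]2(C)OC(=CC2=O)[C@@H](C)[C@H](OCc3ccc(OC)cc3)[C@H]1O[Si](CC)(CC)CC
F3 | step 7 | (R)-3-hydroxy-3-methylhex-5-en-2-one | C=CC[C@@](C)(O)C(C)=O
F4 | step 7 | (2S,3S)-3-[(4S)-2,2-dimethyl-1,3-dioxolan-4-yl]-3-[(4-methoxybenzyl)oxy]-2-methylpropanal | O=C[C@@H](C)[C@H](OCc2ccc(OC)cc2)[C@@H]1COC(C)(C)O1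
F5 | step 7 | (1S,2R,6R)-1-[(4S)-2,2-dimethyl-1,3-dioxolan-4-yl]-3,6-dihydroxy-1-[(4-methoxybenzyl)oxy]-2,6-dimethylnon-8-en-5-one (C3 epimers) | C=CC[C@@](C)(O)C(=O)CC(O)[C@@H](C)[C@H](OCc2ccc(OC)cc2)[C@@H]1COC(C)(C)O1
F6 | step 4 | (S)-4-benzyl-3-{(2S,3S)-3-[(4S)-2,2-dimethyl-1,3-dioxolan-4-yl]-3-hydroxy-2-methylpropanoyl}oxazolidin-2-one | O=C1OC[C@H](Cc2ccccc2)N1C(=O)[C@@H](C)[C@H](O)[C@@H]3COC(C)(C)O3
F7 | step 4 | (2S,3S)-3-[(4S)-2,2-dimethyl-1,3-dioxolan-4-yl]-3-hydroxy-N-methoxy-N,2-dimethylpropanamide | CON(C)C(=O)[C@@H](C)[C@H](O)[C@@H]1COC(C)(C)O1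
F8 | step 4 | (2S,3S)-3-[(4S)-2,2-dimethyl-1,3-dioxolan-4-yl]-N-methoxy-3-[(4-methoxybenzyl)oxy]-N,2-dimethylpropanamide | CON(C)C(=O)[C@@H](C)[C@H](OCc2ccc(OC)cc2)[C@@H]1COC(C)(C)O1
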